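Ring C (C1 carboxyl carbon, C2 OH, C4 depside oxygen, C6 methyl) is cut back to an open tetraketide. C4 sits beta to the C2 ketone, so a C3–C4 alkyne makes it the acceptor for the carboxylate of the benzyl-protected A–B didepside acid 14. In one flask an amine catalyst forges the O–C4 ester bond. The C1 methylene then condenses with the C6 methyl ketone (C1–C6), and ring C aromatises to tridepside ester 26, whose C2 and C4 oxygens differ by origin. The electrophile, benzyl 3,7-dioxooct-4-ynoate 23, is released from a storable diol just before use. One hydrogenolysis then gives the target.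

Key step: step 15

Remark on numbering: in every ring C1 bears the carboxyl carbon, C2 the ortho oxygen, C4 the para oxygen and C6 the methyl group; ring A also carries the acetoxy group at C5.
Remark on stereochemistry: the target has no stereocentre. Pent-4-yn-2-ol is used as the racemate, and the carbinol centres of 15–22 are erased in step 14, so their SMILES carry no configuration.
Remark on geometry: the enol ester that can fold to ring C is the E isomer. Its acyloxy group is trans to the C2 carbonyl, and C5 and C2 are cis.

Step 1
Reactants: 1 orcinol (5-methylbenzene-1,3-diol)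
Product: 3 2,4-dihydroxy-6-methylbenzaldehyde, via aryl iminium chloride 2 (not isolated)
Conditions: POCl3, DMF, 0 °C → rt; then ice-water
Reagents that add atoms: N,N-dimethylformamide CN(C)C=O; water O
Why: Vilsmeier–Haack formylation of the doubly activated ring goes to the carbon next to the methyl group (ortho to one OH, para to the other), and water hydrolyses the iminium salt to the chelated aldehyde that later serves both ring A and ring B.

Step 2
Reactants: 3 2,4-dihydroxy-6-methylbenzaldehyde
Product: 4 2,4-bis(benzyloxy)-6-methylbenzaldehyde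
Conditions: BnBr (2.5 equiv), K2CO3, DMF, 60 °C
Reagents that add atoms: benzyl bromide BrCc1ccccc1
Why: Williamson etherification in warm DMF alkylates the free 4-OH and also the hydrogen-bonded 2-OH.

Step 3
Reactants: 4 2,4-bis(benzyloxy)-6-methylbenzaldehyde
Product: 6 2,4-bis(benzyloxy)-6-methylphenol, via aryl formate 5 (not isolated)
Conditions: mCPBA, CH2Cl2, 0 °C → rt; wash, evaporate; then K2CO3 (cat.), MeOH, rt
Reagents that add atoms: 3-chloroperbenzoic acid OOC(=O)c1cccc(Cl)c1
Why: In this Baeyer–Villiger (Dakin-type) oxidation the electron-rich aryl group migrates in preference to hydrogen, and base-catalysed methanolysis strips the labile formate without touching the benzyl ethers, which places the future O5 of ring A.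

Step 4
Reactants: 6 2,4-bis(benzyloxy)-6-methylphenol
Product: 7 2,4-bis(benzyloxy)-6-methylphenyl acetate
Conditions: Ac2O, DMAP (cat.), pyridine, rt
Reagents that add atoms: acetic anhydride CC(=O)OC(C)=O
Why: DMAP-catalysed O-acetylation of the only free phenol fixes the acetate on O5 while O2 and O4 are still benzylated, so the three ring A oxygens never need to be told apart later.

Step 5
Reactants: 7 2,4-bis(benzyloxy)-6-methylphenyl acetate
Product: 9 3-acetoxy-4,6-bis(benzyloxy)-2-methylbenzaldehyde, via aryl iminium chloride 8 (not isolated)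
Conditions: POCl3, DMF, 0 → 60 °C; then ice-water, rt
Reagents that add atoms: N,N-dimethylformamide CN(C)C=O; water O
Why: Vilsmeier–Haack formylation of a 3,5-dialkoxytoluene pattern attacks the carbon between the methyl and one benzyloxy group (para to the other) rather than the more crowded carbon between both benzyloxy groups, and the non-basic medium leaves the aryl acetate in place.

Step 6
Reactants: 9 3-acetoxy-4,6-bis(benzyloxy)-2-methylbenzaldehyde
Product: 10 3-acetoxy-4,6-bis(benzyloxy)-2-methylbenzoic acid (ring A acid)
Conditions: NaClO2, NaH2PO4, 2-methyl-2-butene, t-BuOH/THF/H2O, rt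
Reagents that add atoms: sodium chlorite [Na+].[O-]Cl=O
Why: Pinnick oxidation converts hindered aromatic aldehydes to acids at mildly acidic pH, where the acetate and benzyl ethers are stable and the alkene scavenger prevents ring chlorination.

Step 7
Reactants: 10 3-acetoxy-4,6-bis(benzyloxy)-2-methylbenzoic acid; 3 2,4-dihydroxy-6-methylbenzaldehyde
Product: 12 4-formyl-3-hydroxy-5-methylphenyl 3-acetoxy-4,6-bis(benzyloxy)-2-methylbenzoate, via trifluoroacetic mixed anhydride 11 (not isolated)
Conditions: (CF3CO)2O, toluene, 0 °C → rt
Reagents that add atoms: none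
Why: In this mixed-anhydride depside esterification the activated, electron-rich 2,6-disubstituted aroyl group acylates the free 4-OH of 3 while the 2-OH is held in a hydrogen bond to the formyl group, and no nucleophilic base is present that could move the acetate.

Step 8
Reactants: 12 4-formyl-3-hydroxy-5-methylphenyl 3-acetoxy-4,6-bis(benzyloxy)-2-methylbenzoate
Product: 13 3-(benzyloxy)-4-formyl-5-methylphenyl 3-acetoxy-4,6-bis(benzyloxy)-2-methylbenzoate
Conditions: BnOH, PPh3, DIAD, THF, 0 °C → rt
Reagents that add atoms: benzyl alcohol OCc1ccccc1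
Why: Mitsunobu etherification of the acidic salicylaldehyde-type phenol runs under neutral conditions that spare the acetate and the depside ester, and the new ether blocks the ortho phenol that would otherwise close a benzodioxinone onto the ynone in step 15.

Step 9
Reactants: 13 3-(benzyloxy)-4-formyl-5-methylphenyl 3-acetoxy-4,6-bis(benzyloxy)-2-methylbenzoate
Product: 14 4-{[3-acetoxy-4,6-bis(benzyloxy)-2-methylbenzoyl]oxy}-2-(benzyloxy)-6-methylbenzoic acid (A–B didepside acid)
Conditions: NaClO2, NaH2PO4, 2-methyl-2-butene, t-BuOH/THF/H2O, rt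
Reagents that add atoms: sodium chlorite [Na+].[O-]Cl=O
Why: A second Pinnick oxidation unveils the ring B carboxyl group from the formyl group, so no ester has to be cleaved in the presence of the acetate, the depside bond and the benzyl ethers.

Step 10
Reactants: 15 pent-4-yn-2-ol (racemic)
Product: 16 tert-butyldimethyl(pent-4-yn-2-yloxy)silane
Conditions: TBSCl, imidazole, CH2Cl2, rt
Reagents that add atoms: tert-butyldimethylsilyl chloride CC(C)(C)[Si](C)(C)Cl
Why: Standard silylation masks the carbinol so that only the alkyne C–H is metallated in the next step.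

Step 11
Reactants: 16 tert-butyldimethyl(pent-4-yn-2-yloxy)silane
Product: 18 5-[(tert-butyldimethylsilyl)oxy]hex-2-ynal, via lithium acetylide 17 (not isolated)
Conditions: n-BuLi, THF, −78 °C; DMF, −78 → 0 °C; reverse quench into aq. KH2PO4/MTBE
Reagents that add atoms: N,N-dimethylformamide CN(C)C=O
Why: Formylation of a lithium acetylide by DMF gives a stable hemiaminal alkoxide, and the buffered reverse quench releases the ynal while keeping the liberated amine protonated so that it cannot add to the triple bond.

Step 12
Reactants: 18 5-[(tert-butyldimethylsilyl)oxy]hex-2-ynal; 19 benzyl acetate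
Product: 21 benzyl 7-[(tert-butyldimethylsilyl)oxy]-3-hydroxyoct-4-ynoate (diastereomer mixture), via lithium enolate of benzyl acetate 20 (not isolated)
Conditions: LiN(iPr)2, THF, −78 °C; then 18, −78 °C; AcOH quench
Reagents that add atoms: none
Why: Acetate aldol addition of a lithium ester enolate to an ynal is a clean 1,2-addition at low temperature, and the configuration of the new carbinol is irrelevant because it is oxidised in step 14.

Step 13
Reactants: 21 benzyl 7-[(tert-butyldimethylsilyl)oxy]-3-hydroxyoct-4-ynoate
Product: 22 benzyl 3,7-dihydroxyoct-4-ynoate (diastereomer mixture)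
Conditions: 48% aq. HF, MeCN, 0 °C → rt
Reagents that add atoms: none
Why: Acidic fluoride desilylation is done while the chain is still a robust alkynediol, so no ynone or beta-keto ester is ever exposed to fluoride or base, and 22 is the form in which the fragment is stored.

Step 14
Reactants: 22 benzyl 3,7-dihydroxyoct-4-ynoate
Product: 23 benzyl 3,7-dioxooct-4-ynoate
Conditions: Dess–Martin periodinane (2.5 equiv), CH2Cl2, 0 °C; short silica plug, used at once
Reagents that add atoms: none
Why: Dess–Martin oxidation converts the propargylic and the homopropargylic carbinol together under non-basic conditions, which limits the prototropic shift of the doubly activated C5 methylene, and any allene tautomer that does form is harmless because its central carbon is the same electrophilic C4.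

Step 15
Reactants: 14 A–B didepside acid; 23 benzyl 3,7-dioxooct-4-ynoate
Product: 26 benzyl 4-{[4-{[3-acetoxy-4,6-bis(benzyloxy)-2-methylbenzoyl]oxy}-2-(benzyloxy)-6-methylbenzoyl]oxy}-2-hydroxy-6-methylbenzoate, via E-enol ester 24 (not isolated), via cyclohexenone aldol adduct 25 (not isolated)
Conditions: DABCO (0.2 equiv), 4 Å MS, THF, 0 °C, slow addition of 23 (1.3 equiv) to 14; then rt → 40 °C
Reagents that add atoms: none
Why: Proposed new method: DABCO either adds to the ynone beta carbon (C4 of ring C) or shifts a C5 proton to give the 1,3-diacylallene, and since the same carbon is the electrophile in both channels the carboxylate of 14 arrives there by addition–elimination or by direct conjugate addition, giving enol ester 24 (O–C4 bond). The closest known reaction types are the tertiary-amine-catalysed addition of carboxylic acids to ynones and propiolates, which gives beta-acyloxy enones, and the mild-base aldol aromatisation of 3,5,7-triketo esters to orsellinates, but their union in one flask is untested. Only E-24 can fold, and because E and Z isomers interconvert through reversible amine addition and through the C5 dienolate, the irreversible ring closure should drain both. Ring C closes by attack of the C1 carbanion on the C6 ketone (C1–C6 bond), a 6-(enolexo)-exo-trig aldol when counted through the ester enolate, giving 25, which loses water by E1cB and enolises at C2 to the phenol, so its two transient stereocentres vanish and none remains to be controlled. The step needs O–C4 addition before any C–C bond formation, which is secured because neither the linear alkyne nor the allene can bring C1 to C6 and because acid 14, kept in excess by the slow addition, buffers the amine so that the beta-keto ester stays largely protonated until the acid is consumed. It also needs the aroyl group to stay on O4, which should follow from the two ortho substituents (CH3 and OBn) of ring B, from the trans placement of the ester relative to the enolate in E-24, and from the sieves that trap the liberated water.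

Step 16
Reactants: 26 tridepside benzyl ester
Product: 27 4-{[4-{[3-acetoxy-4,6-dihydroxy-2-methylbenzoyl]oxy}-2-hydroxy-6-methylbenzoyl]oxy}-2-hydroxy-6-methylbenzoic acid (CNP0154030.0)
Conditions: H2 (1 atm), 10% Pd/C, EtOAc, rt
Reagents that add atoms: none
Why: Catalytic hydrogenolysis removes the three benzyl ethers and the benzyl ester while aryl esters are inert, and the neutral aprotic medium at room temperature guards against O5 → O4 acetyl migration on ring A and against decarboxylation of the ring C acid.

Compound list
1 | orcinol | Cc1cc(O)cc(O)c1 | starting material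
2 | (2,4-dihydroxy-6-methylbenzylidene)dimethyliminium chloride | C[N+](C)=Cc1c(C)cc(O)cc1O.[Cl-] | intermediate
3 | 2,4-dihydroxy-6-methylbenzaldehyde | Cc1cc(O)cc(O)c1C=O | intermediate
4 | 2,4-bis(benzyloxy)-6-methylbenzaldehyde | Cc1cc(OCc2ccccc2)cc(OCc2ccccc2)c1C=O | intermediate
5 | 2,4-bis(benzyloxy)-6-methylphenyl formate | Cc1cc(OCc2ccccc2)cc(OCc2ccccc2)c1OC=O | intermediate
6 | 2,4-bis(benzyloxy)-6-methylphenol | Cc1cc(OCc2ccccc2)cc(OCc2ccccc2)c1O | intermediate
7 | 2,4-bis(benzyloxy)-6-methylphenyl acetate | Cc1cc(OCc2ccccc2)cc(OCc2ccccc2)c1OC(C)=O | intermediate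
8 | [3-acetoxy-4,6-bis(benzyloxy)-2-methylbenzylidene]dimethyliminium chloride | CC(=O)Oc1c(OCc2ccccc2)cc(OCc2ccccc2)c(C=[N+](C)C)c1C.[Cl-] | intermediate
9 | 3-acetoxy-4,6-bis(benzyloxy)-2-methylbenzaldehyde | CC(=O)Oc1c(OCc2ccccc2)cc(OCc2ccccc2)c(C=O)c1C | intermediate
10 | 3-acetoxy-4,6-bis(benzyloxy)-2-methylbenzoic acid | CC(=O)Oc1c(OCc2ccccc2)cc(OCc2ccccc2)c(C(=O)O)c1C | intermediate
11 | 3-acetoxy-4,6-bis(benzyloxy)-2-methylbenzoic trifluoroacetic anhydride | CC(=O)Oc1c(OCc2ccccc2)cc(OCc2ccccc2)c(C(=O)OC(=O)C(F)(F)F)c1C | intermediate
12 | 4-formyl-3-hydroxy-5-methylphenyl 3-acetoxy-4,6-bis(benzyloxy)-2-methylbenzoate | CC(=O)Oc1c(OCc2ccccc2)cc(OCc2ccccc2)c(C(=O)Oc2cc(C)c(C=O)c(O)c2)c1C | intermediate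
13 | 3-(benzyloxy)-4-formyl-5-methylphenyl 3-acetoxy-4,6-bis(benzyloxy)-2-methylbenzoate | CC(=O)Oc1c(OCc2ccccc2)cc(OCc2ccccc2)c(C(=O)Oc2cc(C)c(C=O)c(OCc3ccccc3)c2)c1C | intermediate
14 | 4-{[3-acetoxy-4,6-bis(benzyloxy)-2-methylbenzoyl]oxy}-2-(benzyloxy)-6-methylbenzoic acid | CC(=O)Oc1c(OCc2ccccc2)cc(OCc2ccccc2)c(C(=O)Oc2cc(C)c(C(=O)O)c(OCc3ccccc3)c2)c1C | intermediate
15 | pent-4-yn-2-ol (racemic) | CC(O)CC#C | starting material
16 | tert-butyldimethyl(pent-4-yn-2-yloxy)silane | CC(CC#C)O[Si](C)(C)C(C)(C)C | intermediate
17 | lithium acetylide of 16 | [Li]C#CCC(C)O[Si](C)(C)C(C)(C)C | intermediate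
18 | 5-[(tert-butyldimethylsilyl)oxy]hex-2-ynal | CC(CC#CC=O)O[Si](C)(C)C(C)(C)C | intermediate
19 | benzyl acetate | CC(=O)OCc1ccccc1 | starting material
20 | lithium enolate of benzyl acetate | [Li]OC(=C)OCc1ccccc1 | intermediate
21 | benzyl 7-[(tert-butyldimethylsilyl)oxy]-3-hydroxyoct-4-ynoate | CC(CC#CC(O)CC(=O)OCc1ccccc1)O[Si](C)(C)C(C)(C)C | intermediate
22 | benzyl 3,7-dihydroxyoct-4-ynoate | CC(O)CC#CC(O)CC(=O)OCc1ccccc1 | intermediate
23 | benzyl 3,7-dioxooct-4-ynoate | CC(=O)CC#CC(=O)CC(=O)OCc1ccccc1 | intermediate
24 | benzyl (E)-5-(A–B aroyloxy)-3,7-dioxooct-4-enoate | CC(=O)Oc1c(OCc2ccccc2)cc(OCc2ccccc2)c(C(=O)Oc2cc(C)c(C(=O)O/C(CC(C)=O)=C/C(=O)CC(=O)OCc3ccccc3)c(OCc3ccccc3)c2)c1C | intermediate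
25 | benzyl 4-(A–B aroyloxy)-6-hydroxy-6-methyl-2-oxocyclohex-3-ene-1-carboxylate (transient, configuration undefined) | CC(=O)Oc1c(OCc2ccccc2)cc(OCc2ccccc2)c(C(=O)Oc2cc(C)c(C(=O)OC3=CC(=O)C(C(=O)OCc4ccccc4)C(C)(O)C3)c(OCc3ccccc3)c2)c1C | intermediate
26 | benzyl 4-{[4-{[3-acetoxy-4,6-bis(benzyloxy)-2-methylbenzoyl]oxy}-2-(benzyloxy)-6-methylbenzoyl]oxy}-2-hydroxy-6-methylbenzoate | CC(=O)Oc1c(OCc2ccccc2)cc(OCc2ccccc2)c(C(=O)Oc2cc(C)c(C(=O)Oc3cc(C)c(C(=O)OCc4ccccc4)c(O)c3)c(OCc3ccccc3)c2)c1C | intermediate
27 | 4-{[4-{[3-acetoxy-4,6-dihydroxy-2-methylbenzoyl]oxy}-2-hydroxy-6-methylbenzoyl]oxy}-2-hydroxy-6-methylbenzoic acid (CNP0154030.0) | CC(=O)Oc1c(O)cc(O)c(C(=O)Oc2cc(C)c(C(=O)Oc3cc(C)c(C(=O)O)c(O)c3)c(O)c2)c1C | target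

Total step count: 16.
Longest linear sequence: 11 steps (steps 1–9, 15, 16). The ynone branch contributes steps 10–14.

Steps most likely to fail

Step 15. Several processes could undermine the cascade:
- self-condensation of the ynedione through its acidic methylenes
- reversal of the oxa-Michael addition
- transfer of the aroyl group to the enolate
- hydrolysis of the enol ester by the water of aromatisation before ring closure

The fallback is the classical depside esterification, which is known chemistry. It sets out from 14. Commercial orsellinic acid is alkylated at the carboxylate only (BnBr, KHCO3, DMF, rt) to give benzyl 2,4-dihydroxy-6-methylbenzoate F1. Acid 14 is then joined to the unchelated 4-OH of F1 through its trifluoroacetic mixed anhydride ((CF3CO)2O, toluene, rt), exactly as in step 7. This comes back to the route at 26.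

Step 14. The activated C1 methylene may be over-oxidised, or a prototropic alkyne-to-allene shift may be followed by oligomerisation while the product is concentrated. The fallback postpones the C6 ketone until the O–C4 bond exists, so the skipped ynedione is never handled. It sets out from 22. MnO2 in CH2Cl2 oxidises only the propargylic carbinol to benzyl 7-hydroxy-3-oxooct-4-ynoate F2. DABCO-catalysed addition of acid 14 gives benzyl (E)-5-(A–B aroyloxy)-7-hydroxy-3-oxooct-4-enoate F3. Dess–Martin periodinane then oxidises the remaining carbinol. This comes back to the route at 24, which is treated with DABCO and sieves to close to 26.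

Step 5. Formylation may occur at the carbon between the two benzyloxy groups, or the acetate or a benzyl ether may be lost in the acidic chloroiminium medium. The fallback replaces electrophilic formylation with bromination, halogen–lithium exchange and carboxylation, using a silyl group as placeholder for the acetate. It sets out from 6 and proceeds as follows:
- TBSCl/imidazole gives [2,4-bis(benzyloxy)-6-methylphenoxy](tert-butyl)dimethylsilane F4.
- NBS in MeCN at 0 °C brominates next to the methyl group to give [4,6-bis(benzyloxy)-3-bromo-2-methylphenoxy](tert-butyl)dimethylsilane F5.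
- n-BuLi (THF, −78 °C) followed by CO2 gives 4,6-bis(benzyloxy)-3-[(tert-butyldimethylsilyl)oxy]-2-methylbenzoic acid F6.
- Bu4NF/AcOH gives 4,6-bis(benzyloxy)-3-hydroxy-2-methylbenzoic acid F7.
- Ac2O/pyridine with an aqueous work-up acetylates the phenol.

This comes back to the route at 10 and replaces steps 4–6.

Further compounds
F1 | step 15 | benzyl 2,4-dihydroxy-6-methylbenzoate | Cc1cc(O)cc(O)c1C(=O)OCc1ccccc1
F2 | step 14 | benzyl 7-hydroxy-3-oxooct-4-ynoate | CC(O)CC#CC(=O)CC(=O)OCc1ccccc1
F3 | step 14 | benzyl (E)-5-(A–B aroyloxy)-7-hydroxy-3-oxooct-4-enoate | CC(=O)Oc1c(OCc2ccccc2)cc(OCc2ccccc2)c(C(=O)Oc2cc(C)c(C(=O)O/C(CC(C)O)=C/C(=O)CC(=O)OCc3ccccc3)c(OCc3ccccc3)c2)c1C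
F4 | step 5 | [2,4-bis(benzyloxy)-6-methylphenoxy](tert-butyl)dimethylsilane | Cc1cc(OCc2ccccc2)cc(OCc2ccccc2)c1O[Si](C)(C)C(C)(C)C
F5 | step 5 | [4,6-bis(benzyloxy)-3-bromo-2-methylphenoxy](tert-butyl)dimethylsilane | Cc1c(Br)c(OCc2ccccc2)cc(OCc2ccccc2)c1O[Si](C)(C)C(C)(C)C
F6 | step 5 | 4,6-bis(benzyloxy)-3-[(tert-butyldimethylsilyl)oxy]-2-methylbenzoic acid | Cc1c(C(=O)O)c(OCc2ccccc2)cc(OCc2ccccc2)c1O[Si](C)(C)C(C)(C)C
F7 | step 5 | 4,6-bis(benzyloxy)-3-hydroxy-2-methylbenzoic acid | Cc1c(C(=O)O)c(OCc2ccccc2)cc(OCc2ccccc2)c1O
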